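**Retrosynthetic overview**
1. The last bond made is the quaternary C4–acyl bond: target 24 ⇒ alkene lactone 18 + furyl thioester 23, joined by an iron/nickel-catalysed Markovnikov hydroacylation (fragment union, quaternary centre).
2. 18 ⇒ epoxy ketone 15 by epoxide-opening lactonization (lactone ring, formed second) ⇒ enone 14 ⇒ vinyl ester 12 + but-3-en-2-one (cross-metathesis, then catalytic asymmetric epoxidation).
3. 12 ⇒ δ-lactone 10 by Ireland–Claisen ring contraction (cyclohexene ring, formed first; one carbinol centre sets the quaternary and the adjacent tertiary centre).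
4. 10 ⇒ iodo ester 3 + dienal 7 by enantioselective alkylzinc addition; 3 from 3-methyloxolan-2-one, 7 from acrolein dimethyl acetal + ethyl propenyl ether.
5. 23 ⇒ furan-3-carbaldehyde + malonic acid (condensation, alkene hydrogenation, thioesterification).

Assumption: operations run in one flask or on the crude product count as one step; 1 is used as the racemate because its stereocentre is erased in step 4.

**Route**

Step 1
Reactants: 1 3-methyloxolan-2-one (racemic)
Product: 3 methyl 4-iodo-2-methylbutanoate (racemic), via trimethylsilyl 4-iodo-2-methylbutanoate 2 (not isolated)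
Conditions: Me3SiI (1.2 equiv), CH2Cl2, 23 °C; then MeOH, 50 °C
Reagents that add atoms: iodotrimethylsilane, C[Si](C)(C)I; methanol, CO
Why: Me3SiI silylates the lactone carbonyl and iodide opens the ring by SN2 attack at the O–CH2 carbon (Jung–Olah silyl iodide lactone cleavage), after which the silyl ester is methanolysed under the acid generated (Fischer esterification); the stereocentre stays racemic and is erased in step 4.

Step 2
Reactants: 4 3,3-dimethoxyprop-1-ene; 5 1-ethoxyprop-1-ene (E/Z mixture)
Product: 7 (2E)-2-methylpenta-2,4-dienal, via 1-ethoxy-1,3-dimethoxy-2-methylpent-4-ene 6 (not isolated)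
Conditions: ZnCl2 (2 mol%), EtOAc, 0 → 35 °C; then AcOH, NaOAc, H2O, 90 °C
Reagents that add atoms: water, O
Why: Lewis-acid ionisation of the acetal gives an allylic oxocarbenium ion that the enol ether captures at the acetal carbon (Müller–Cunradi–Pieroh/Isler acetal–enol ether condensation, a Mukaiyama-type addition), and aqueous acid then hydrolyses the mixed acetal and eliminates methanol to the conjugated enal, which equilibrates to the E isomer (formyl trans to vinyl).

Step 3
Reactants: 3 methyl 4-iodo-2-methylbutanoate; 7 (2E)-2-methylpenta-2,4-dienal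
Product: 10 (6R)-3-methyl-6-[(2E)-penta-2,4-dien-2-yl]oxan-2-one (3RS), via bis(4-methoxy-3-methyl-4-oxobutyl)zinc 8 (not isolated), via methyl (5R,6E)-5-hydroxy-2,6-dimethylnona-6,8-dienoate 9 (not isolated)
Conditions: 3 (4 equiv), Et2Zn (neat), CuI (0.5 mol%), 50 °C, then vacuum; (1S,2S)-N,N'-bis(trifluoromethylsulfonyl)cyclohexane-1,2-diamine (8 mol%), Ti(O-i-Pr)4 (2 equiv), PhMe, −20 °C, then 7; aq. NH4Cl; then PPTS (5 mol%), PhMe, 40 °C
Reagents that add atoms: none
Why: Copper-catalysed iodine–zinc exchange gives the ester-bearing dialkylzinc, whose titanium bis(sulfonamide)-catalysed 1,2-addition to the enal (Yoshioka–Ohno/Knochel enantioselective alkylzinc addition) occurs on the Re face under the (S,S) ligand to set the (R) carbinol centre, and the δ-hydroxy ester then closes to the lactone (acid-catalysed lactonization).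

Step 4
Reactants: 10 (6R)-3-methyl-6-[(2E)-penta-2,4-dien-2-yl]oxan-2-one
Product: 12 triisopropylsilyl (1S,2R)-2-ethenyl-1,3-dimethylcyclohex-3-ene-1-carboxylate, via triisopropylsilyl ketene acetal 11 (not isolated)
Conditions: LiN(i-Pr)2, THF, −78 °C; i-Pr3SiOTf, −78 → 23 °C; then PhMe, 105 °C
Reagents that add atoms: triisopropylsilyl trifluoromethanesulfonate, CC(C)[Si](OS(=O)(=O)C(F)(F)F)(C(C)C)C(C)C
Why: Ireland–Claisen rearrangement of the lactone silyl ketene acetal (ring contraction): the two-carbon tether enforces a boat transition state, so the (6R) C–O centre and the E alkene are relayed suprafacially into the (1S) quaternary and (2R) tertiary centres with the carboxyl cis to the vinyl group, and the cyclohexene ring is formed.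

Step 5
Reactants: 12 triisopropylsilyl (1S,2R)-2-ethenyl-1,3-dimethylcyclohex-3-ene-1-carboxylate; 13 but-3-en-2-one
Product: 14 triisopropylsilyl (1S,2R)-1,3-dimethyl-2-[(1E)-3-oxobut-1-en-1-yl]cyclohex-3-ene-1-carboxylate
Conditions: second-generation Hoveyda–Grubbs catalyst RuCl2(H2IMes)(=CH-C6H4-2-O-i-Pr) (5 mol%), 13 (5 equiv), 1,4-benzoquinone (10 mol%), CH2Cl2, 40 °C
Reagents that add atoms: none
Why: Ruthenium-catalysed olefin cross-metathesis between the monosubstituted vinyl group and the electron-poor enone partner is selective for the E enone and leaves the trisubstituted ring alkene untouched; no stereocentre is changed.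

Step 6
Reactants: 14 triisopropylsilyl (1S,2R)-1,3-dimethyl-2-[(1E)-3-oxobut-1-en-1-yl]cyclohex-3-ene-1-carboxylate
Product: 15 triisopropylsilyl (1S,2R)-2-[(2R,3S)-3-acetyloxiran-2-yl]-1,3-dimethylcyclohex-3-ene-1-carboxylate
Conditions: La(O-i-Pr)3 (10 mol%), (R)-BINOL (10 mol%), Ph3As=O (10 mol%), t-BuOOH (1.5 equiv), 4 Å MS, THF, 23 °C
Reagents that add atoms: tert-butyl hydroperoxide, CC(C)(C)OO
Why: Nucleophilic (Weitz–Scheffer type) epoxidation by the Shibasaki lanthanum–BINOL peroxide attacks only the enone, keeps the trans geometry and, under control of the (R)-BINOL catalyst (αS,βR series), gives the (2R,3S)-oxirane.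

Step 7
Reactants: 15 triisopropylsilyl (1S,2R)-2-[(2R,3S)-3-acetyloxiran-2-yl]-1,3-dimethylcyclohex-3-ene-1-carboxylate
Product: 18 (3S,3aR,7aS)-3-[(1S)-1-(acetyloxy)-2-oxopropyl]-4,7a-dimethyl-3a,6,7,7a-tetrahydro-2-benzofuran-1(3H)-one, via epoxy acid 16 (not isolated), via hydroxy lactone 17 (not isolated)
Conditions: CF3CO2H (10 equiv), CH2Cl2, 0 °C; evaporate; then Ac2O, pyridine, DMAP (5 mol%), CH2Cl2, 0 °C
Reagents that add atoms: acetic anhydride, CC(=O)OC(C)=O
Why: Acid cleaves the silyl ester and the carboxyl opens the protonated epoxide at the β-carbon by a 5-exo-tet SN2 attack with inversion (epoxide-opening lactonization), which closes the cis-fused γ-lactone with the (3S) C–O centre and leaves the α-oxygen as the (1S) alcohol, acetylated in the same flask (DMAP-catalysed acylation).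

Step 8
Reactants: 19 furan-3-carbaldehyde; 20 propanedioic acid
Product: 21 (2E)-3-(furan-3-yl)prop-2-enoic acid
Conditions: pyridine, piperidine (10 mol%), 90 °C
Reagents that add atoms: none
Why: Knoevenagel–Doebner condensation with loss of carbon dioxide gives the thermodynamically favoured E acrylic acid; no stereocentre is formed.

Step 9
Reactants: 21 (2E)-3-(furan-3-yl)prop-2-enoic acid
Product: 22 3-(furan-3-yl)propanoic acid
Conditions: H2 (1 atm), RhCl(PPh3)3 (3 mol%), PhH/EtOH (1:1), 40 °C
Reagents that add atoms: none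
Why: Homogeneous hydrogenation with Wilkinson's catalyst saturates the disubstituted acrylic alkene and does not touch the aromatic furan.

Step 10
Reactants: 22 3-(furan-3-yl)propanoic acid
Product: 23 S-(pyridin-2-yl) 3-(furan-3-yl)propanethioate
Conditions: 2,2'-dipyridyl disulfide, PPh3, CH2Cl2, 23 °C
Reagents that add atoms: 2,2'-dipyridyl disulfide, c1ccc(SSc2ccccn2)nc1
Why: Mukaiyama redox condensation (Corey–Nicolaou thioester formation) activates the acid through an acyloxyphosphonium ion that the pyridinethiolate captures under neutral conditions.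

Step 11
Reactants: 18 (3S,3aR,7aS)-3-[(1S)-1-(acetyloxy)-2-oxopropyl]-4,7a-dimethyl-3a,6,7,7a-tetrahydro-2-benzofuran-1(3H)-one; 23 S-(pyridin-2-yl) 3-(furan-3-yl)propanethioate
Product: 24 (3S,3aR,4S,7aS)-3-[(1S)-1-(acetyloxy)-2-oxopropyl]-4-[3-(furan-3-yl)propanoyl]-4,7a-dimethylhexahydro-2-benzofuran-1(3H)-one
Conditions: Fe(acac)3 (30 mol%), NiBr2(dme) (15 mol%), 4,4'-di-tert-butyl-2,2'-bipyridine (18 mol%), PhSiH3 (2.5 equiv), 23 (2 equiv), THF/i-PrOH (4:1), 30 °C
Reagents that add atoms: none
Why: Proposed new method: iron/nickel dual-catalytic Markovnikov hydroacylation of an unactivated trisubstituted alkene by a thioester, in which the iron hydride made from Fe(acac)3 and PhSiH3 transfers a hydrogen atom to C5 of 18, the tertiary C4 radical is captured by the acyl–nickel thiolate formed by oxidative addition of zerovalent nickel into the C–S bond of 23, and reductive elimination from trivalent nickel forges the C4–acyl bond and the quaternary centre; capture should occur on the convex α-face, anti to the lactone ring and its acetoxy-ketone arm that cover the β-face, giving the (4S) centre; the closest known reactions are iron/nickel hydrogen-atom-transfer hydroarylation of alkenes to quaternary carbons and nickel-catalysed reductive acylation of tertiary alkyl radicals generated from halides or redox-active esters.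

**Compound list**

1 | 3-methyloxolan-2-one (racemic) | CC1CCOC1=O | starting material
2 | trimethylsilyl 4-iodo-2-methylbutanoate (racemic) | CC(CCI)C(=O)O[Si](C)(C)C | intermediate
3 | methyl 4-iodo-2-methylbutanoate (racemic) | COC(=O)C(C)CCI | intermediate
4 | 3,3-dimethoxyprop-1-ene | C=CC(OC)OC | starting material
5 | 1-ethoxyprop-1-ene (E/Z mixture) | CCOC=CC | starting material
6 | 1-ethoxy-1,3-dimethoxy-2-methylpent-4-ene (diastereomer mixture) | C=CC(OC)C(C)C(OC)OCC | intermediate
7 | (2E)-2-methylpenta-2,4-dienal | O=C/C(C)=C/C=C | intermediate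
8 | bis(4-methoxy-3-methyl-4-oxobutyl)zinc | COC(=O)C(C)CC[Zn]CCC(C)C(=O)OC | intermediate
9 | methyl (5R,6E)-5-hydroxy-2,6-dimethylnona-6,8-dienoate (2RS) | COC(=O)C(C)CC[C@@H](O)/C(C)=C/C=C | intermediate
10 | (6R)-3-methyl-6-[(2E)-penta-2,4-dien-2-yl]oxan-2-one (3RS) | CC1CC[C@@H](OC1=O)/C(C)=C/C=C | intermediate
11 | triisopropyl{[(6R)-3-methyl-6-[(2E)-penta-2,4-dien-2-yl]-5,6-dihydro-4H-pyran-2-yl]oxy}silane (triisopropylsilyl ketene acetal) | CC1=C(O[Si](C(C)C)(C(C)C)C(C)C)O[C@H](CC1)/C(C)=C/C=C | intermediate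
12 | triisopropylsilyl (1S,2R)-2-ethenyl-1,3-dimethylcyclohex-3-ene-1-carboxylate | CC(C)[Si](OC(=O)[C@@]1(C)CCC=C(C)[C@H]1C=C)(C(C)C)C(C)C | intermediate
13 | but-3-en-2-one | CC(=O)C=C | starting material
14 | triisopropylsilyl (1S,2R)-1,3-dimethyl-2-[(1E)-3-oxobut-1-en-1-yl]cyclohex-3-ene-1-carboxylate | CC(C)[Si](OC(=O)[C@@]1(C)CCC=C(C)[C@H]1/C=C/C(C)=O)(C(C)C)C(C)C | intermediate
15 | triisopropylsilyl (1S,2R)-2-[(2R,3S)-3-acetyloxiran-2-yl]-1,3-dimethylcyclohex-3-ene-1-carboxylate | CC(C)[Si](OC(=O)[C@@]1(C)CCC=C(C)[C@H]1[C@H]2O[C@@H]2C(C)=O)(C(C)C)C(C)C | intermediate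
16 | (1S,2R)-2-[(2R,3S)-3-acetyloxiran-2-yl]-1,3-dimethylcyclohex-3-ene-1-carboxylic acid (epoxy acid) | OC(=O)[C@@]1(C)CCC=C(C)[C@H]1[C@H]2O[C@@H]2C(C)=O | intermediate
17 | (3S,3aR,7aS)-3-[(1S)-1-hydroxy-2-oxopropyl]-4,7a-dimethyl-3a,6,7,7a-tetrahydro-2-benzofuran-1(3H)-one (hydroxy lactone) | O[C@H](C(C)=O)[C@H]1OC(=O)[C@@]2(C)CCC=C(C)[C@@H]12 | intermediate
18 | (3S,3aR,7aS)-3-[(1S)-1-(acetyloxy)-2-oxopropyl]-4,7a-dimethyl-3a,6,7,7a-tetrahydro-2-benzofuran-1(3H)-one | CC(=O)O[C@H](C(C)=O)[C@H]1OC(=O)[C@@]2(C)CCC=C(C)[C@@H]12 | intermediate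
19 | furan-3-carbaldehyde | O=Cc1ccoc1 | starting material
20 | propanedioic acid | OC(=O)CC(O)=O | starting material
21 | (2E)-3-(furan-3-yl)prop-2-enoic acid | OC(=O)/C=C/c1ccoc1 | intermediate
22 | 3-(furan-3-yl)propanoic acid | OC(=O)CCc1ccoc1 | intermediate
23 | S-(pyridin-2-yl) 3-(furan-3-yl)propanethioate | O=C(CCc1ccoc1)Sc1ccccn1 | intermediate
24 | (3S,3aR,4S,7aS)-3-[(1S)-1-(acetyloxy)-2-oxopropyl]-4-[3-(furan-3-yl)propanoyl]-4,7a-dimethylhexahydro-2-benzofuran-1(3H)-one | CC(=O)O[C@H](C(C)=O)[C@H]1OC(=O)[C@@]2(C)CCC[C@](C)(C(=O)CCc3ccoc3)[C@@H]12 | target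

**Step count**

Total step count: 11. Longest linear sequence: 7 steps (step 1 or 2, then 3, 4, 5, 6, 7, 11); steps 8–10 build the second fragment in parallel.

**Steps most likely to fail, with fallbacks**

Step 11 (the proposed hydroacylation). Risks are simple hydrogenation or isomerization of the alkene, slow capture of the hindered tertiary radical by acyl–nickel, and incomplete facial selectivity. The fallback uses known chemistry, sets out from 18 and comes back at 24. Anhydrous HBr in CH2Cl2 at −78 °C adds in the Markovnikov sense to give the tertiary bromide (3S,3aR,7aS)-3-[(1S)-1-(acetyloxy)-2-oxopropyl]-4-bromo-4,7a-dimethylhexahydro-2-benzofuran-1(3H)-one F1 (either C4 epimer). The established nickel-catalysed reductive acylation of tertiary alkyl bromides with carboxylic acids (acid 22, Boc2O, Ni(acac)2, 2,2'-bipyridine, Zn, MgCl2, DMA, 25 °C) then gives 24. The stereo-determining event is the same capture of the planar radical on the open α-face, so this answers the reactivity risk but not the selectivity risk.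

Step 4 (Ireland–Claisen ring contraction). Risks are a slow boat-type rearrangement of the trisubstituted dienyl unit and competing elimination or ketene formation from the lactone enolate. The fallback sets out from 7 and comes back at 12. Wittig methylenation (Ph3P=CH2, THF, 0 °C) gives (3E)-3-methylhexa-1,3,5-triene F2. An enantioselective Diels–Alder reaction with 2-methylprop-2-enal under a Corey oxazaborolidinium triflimide catalyst follows; the catalyst enantiomer is chosen on a test run to give the 1S,2R series. Ortho regiochemistry and an endo formyl group cis to the vinyl group are expected, giving (1S,2R)-2-ethenyl-1,3-dimethylcyclohex-3-ene-1-carbaldehyde F3. Pinnick oxidation (NaClO2, NaH2PO4, 2-methylbut-2-ene) gives (1S,2R)-2-ethenyl-1,3-dimethylcyclohex-3-ene-1-carboxylic acid F4, and silylation (i-Pr3SiCl, imidazole, DMF) gives 12.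

Step 6 (asymmetric epoxidation of a hindered enone). Risks are slow peroxide addition at the crowded β-carbon, γ-deprotonation of the doubly activated ring-fusion C–H, and a mismatch between catalyst and substrate. The fallback sets out from 12 and comes back at 15. Cross-metathesis of 12 with (R)-but-3-en-2-ol (same ruthenium catalyst) gives triisopropylsilyl (1S,2R)-2-[(1E,3R)-3-hydroxybut-1-en-1-yl]-1,3-dimethylcyclohex-3-ene-1-carboxylate F5. Sharpless asymmetric epoxidation (Ti(O-i-Pr)4, D-(−)-diisopropyl tartrate, t-BuOOH, 4 Å MS, CH2Cl2, −20 °C; matched pair, reagent-controlled face) gives triisopropylsilyl (1S,2R)-2-{(2R,3R)-3-[(1R)-1-hydroxyethyl]oxiran-2-yl}-1,3-dimethylcyclohex-3-ene-1-carboxylate F6. Dess–Martin oxidation of the carbinol then gives 15.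

**Further compounds**

F1 | step 11 | (3S,3aR,7aS)-3-[(1S)-1-(acetyloxy)-2-oxopropyl]-4-bromo-4,7a-dimethylhexahydro-2-benzofuran-1(3H)-one | CC(=O)O[C@H](C(C)=O)[C@H]1OC(=O)[C@@]2(C)CCCC(C)(Br)[C@@H]12
F2 | step 4 | (3E)-3-methylhexa-1,3,5-triene | C=C/C(C)=C/C=C
F3 | step 4 | (1S,2R)-2-ethenyl-1,3-dimethylcyclohex-3-ene-1-carbaldehyde | O=C[C@@]1(C)CCC=C(C)[C@H]1C=C
F4 | step 4 | (1S,2R)-2-ethenyl-1,3-dimethylcyclohex-3-ene-1-carboxylic acid | OC(=O)[C@@]1(C)CCC=C(C)[C@H]1C=C
F5 | step 6 | triisopropylsilyl (1S,2R)-2-[(1E,3R)-3-hydroxybut-1-en-1-yl]-1,3-dimethylcyclohex-3-ene-1-carboxylate | CC(C)[Si](OC(=O)[C@@]1(C)CCC=C(C)[C@H]1/C=C/[C@@H](C)O)(C(C)C)C(C)C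
F6 | step 6 | triisopropylsilyl (1S,2R)-2-{(2R,3R)-3-[(1R)-1-hydroxyethyl]oxiran-2-yl}-1,3-dimethylcyclohex-3-ene-1-carboxylate | CC(C)[Si](OC(=O)[C@@]1(C)CCC=C(C)[C@H]1[C@H]2O[C@@H]2[C@@H](C)O)(C(C)C)C(C)C
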